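**Strategy.** Marrubiin supplies rings A and B with all six decalin stereocentres. Its furan is excised to the C13 acid, and the derived 9α,13-spirolactone is rebuilt into a spiro 2-methyleneoxolan-3-one (ring C). The route rests on disconnecting the dihydrofuran (ring D) at C13–C14 and O–C16: a palladium-catalysed decarboxylative [3+2] cycloaddition of vinylethylene carbonate adds its alkoxide to C16 and its allyl terminus to C13 in one operation. It exploits the C12 ketone, which makes the exocyclic C13=C16 bond electrophilic at C16 and nucleophilic at C13, and it sets quaternary C13 under ligand control. The surplus vinyl group is then cut back to the C14=C15 enol ether.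

Key step: step 8

Remark: labdane numbering is used (ring A C1–C5/C10, ring B C5–C10, ring C the oxolan-3-one O/C9/C11/C12/C13, ring D the dihydrofuran C13/C14/C15/O/C16); marrubiin is taken as a purchasable natural product; C12 in 6–9 and C14 in 12–13 are carried as epimer mixtures (left undefined in the SMILES) because both centres are erased later.

Step 1
Reactants: 1 marrubiin
Product: 2 marrubenol (15,16-epoxylabda-13(16),14-diene-6β,9α,19-triol)
Conditions: LiAlH4, THF, 0 °C to reflux; NaOH aq. work-up
Reagents that add atoms: none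
Why: Hydride reduction of the 19,6β-lactone should give the 6β,19-diol while the furan and the tertiary 9α-hydroxyl stay untouched and no stereocentre is affected (lactone reduction).

Step 2
Reactants: 2 marrubenol
Product: 3 6β,19-O-(di-tert-butylsilylene)marrubenol
Conditions: tBu2Si(OTf)2, 2,6-lutidine, CH2Cl2, 0 °C to rt
Reagents that add atoms: di-tert-butylsilyl bis(trifluoromethanesulfonate), CC(C)(C)[Si](OS(=O)(=O)C(F)(F)F)(OS(=O)(=O)C(F)(F)F)C(C)(C)C
Why: Silylene acetal formation, in which the primary 19-hydroxyl is silylated first and the second Si–O bond closes intramolecularly onto the syn-axial 6β-hydroxyl, while the tertiary 9α-hydroxyl on the opposite face cannot be bridged and stays free.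

Step 3
Reactants: 3 6β,19-O-(di-tert-butylsilylene)marrubenol
Product: 5 silylene-protected 14,15,16-trinorlabdan-13,9α-olide (spiro γ-lactone), via hydroxy acid 4 (not isolated)
Conditions: RuCl3·xH2O (cat.), NaIO4, CCl4/MeCN/H2O, 0 °C to rt; then EDC·HCl, DMAP, CH2Cl2, rt
Reagents that add atoms: sodium periodate, [Na+].[O-]I(=O)(=O)=O; water, O
Why: RuO4 generated in situ should degrade the electron-rich 3-substituted furan to the C13 carboxylic acid (furan as masked carboxyl), and carbodiimide activation then closes the γ-lactone onto the 9α-hydroxyl with C9 unchanged because only the acyl C–O bond is formed (Steglich-type lactonisation).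

Step 4
Reactants: 5 spiro γ-lactone
Product: 6 12-hydroxy spiro γ-lactone (C12 epimers)
Conditions: KN(SiMe3)2, THF, −78 °C; 2-(phenylsulfonyl)-3-phenyloxaziridine, −78 °C; NH4Cl aq.
Reagents that add atoms: 2-(phenylsulfonyl)-3-phenyloxaziridine, O=S(=O)(c1ccccc1)N1OC1c1ccccc1
Why: Enolate α-hydroxylation with an N-sulfonyloxaziridine at C12, the only enolisable position; the C12 configuration is irrelevant because this carbon becomes the ketone in step 7.

Step 5
Reactants: 6 12-hydroxy spiro γ-lactone
Product: 7 12-(trimethylsilyloxy) spiro γ-lactone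
Conditions: TMSCl, imidazole, CH2Cl2, 0 °C
Reagents that add atoms: chlorotrimethylsilane, C[Si](C)(C)Cl
Why: Silyl ether formation masks the 12-hydroxyl so that it does not consume the titanium reagent of step 6.

Step 6
Reactants: 7 12-(trimethylsilyloxy) spiro γ-lactone
Product: 9 silylene-protected 9α,13-epoxy-14,15-dinorlabd-13(16)-en-12-ol (exocyclic enol ether allylic alcohol), via silylated enol ether 8 (not isolated)
Conditions: Cp2TiMe2, toluene, 70 °C, dark; then K2CO3, MeOH, 0 °C
Reagents that add atoms: dimethyltitanocene, [Ti+4].[CH3-].[CH3-].c1cc[cH-]c1.c1cc[cH-]c1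
Why: Petasis methylenation of the lactone carbonyl (as used on sugar lactones to give exo-glycals) installs C16 as the exocyclic enol ether under neutral conditions, and basic methanolysis then removes the trimethylsilyl group without touching the acid-labile enol ether or the silylene.

Step 7
Reactants: 9 exocyclic enol ether allylic alcohol
Product: 10 silylene-protected 9α,13-epoxy-14,15-dinorlabd-13(16)-en-12-one (spiro 2-methyleneoxolan-3-one)
Conditions: MnO2 (activated), CH2Cl2, rt; used at once
Reagents that add atoms: none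
Why: Chemoselective allylic alcohol oxidation by MnO2 under neutral conditions should give the exo-methylene ketone without the acid that would isomerise the enol ether into the ring.

Step 8
Reactants: 10 spiro 2-methyleneoxolan-3-one; 11 4-vinyl-1,3-dioxolan-2-one (racemic)
Product: 12 (13R)-6β,19-O-(di-tert-butylsilylene)-9α,13:15,16-diepoxy-14-vinyllabdan-12-one (C14 epimers)
Conditions: Pd2(dba)3·CHCl3 (2.5 mol%), BINOL N,N-bis(1-phenylethyl)phosphoramidite (10 mol%, single enantiomer), 11 (1.5 equiv), THF, 0 °C to rt
Reagents that add atoms: none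
Why: Zerovalent palladium ionises 11 with loss of CO2 to a zwitterionic π-allylpalladium alkoxide, whose alkoxide adds in oxa-Michael fashion to the exposed exocyclic C16 (O–C16) and whose allyl unit is then attacked at its internal carbon by the resulting C13 enolate (C13–C14). The closest known reaction type is the palladium-catalysed decarboxylative [3+2] cycloaddition of vinylethylene carbonates or vinyloxiranes with electron-poor alkenes. Ring D closes by 5-exo attack of the enolate carbon on the allyl terminus, leaving the vinyl group exocyclic; closure at the distal terminus would need a seven-membered ring. The quaternary C13 is set by the chiral ligand: the plane of ring C bisects C8–C9–C10 and is flanked almost symmetrically by C17H3 and C1H2, so the substrate should exert little facial bias, and the ligand enantiomer is chosen that places C14 on the face syn to C10. C14 is not controlled and is erased in step 10. The step needs conjugate over carbonyl addition and C- over O-allylation, which the unhindered terminal methylene, the hindered C12 carbonyl and the five-membered ring size should secure.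

Step 9
Reactants: 12 14-vinyl spiro oxolane
Product: 13 (13R)-6β,19-O-(di-tert-butylsilylene)-9α,13:15,16-diepoxy-12-oxolabdane-14-carbaldehyde (C14 epimers)
Conditions: O3, CH2Cl2, −78 °C; then PPh3, −78 °C to rt
Reagents that add atoms: ozone, [O-][O+]=O
Why: Ozonolysis with reductive work-up cleaves the only C=C bond to the C14 aldehyde, while the ketone, ethers and silylene are inert at −78 °C and C13 is untouched.

Step 10
Reactants: 13 C14 aldehyde
Product: 14 (13R)-6β,19-O-(di-tert-butylsilylene)-9α,13:15,16-diepoxylabd-14-en-12-one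
Conditions: [Rh(cod)(OMe)]2 (2 mol%), Xantphos, 3-methoxybenzoic acid (cat.), norbornadiene, THF, 60 °C
Reagents that add atoms: none
Why: Rhodium-catalysed transfer dehydroformylation (aldehyde C–H activation, CO de-insertion, β-hydride elimination) can eliminate only toward C15 because C13 is quaternary, so it should give the C14=C15 enol ether while norbornadiene takes up H2 and CO; C13 is not involved.

Step 11
Reactants: 14 silylene-protected dihydrofuran
Product: 15 (13R)-9α,13:15,16-diepoxy-6β,19-dihydroxylabd-14-en-12-one (target)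
Conditions: HF·pyridine, pyridine, THF, 0 °C
Reagents that add atoms: none
Why: Fluoride cleavage of the silylene under pyridine-buffered conditions should free the 6β,19-diol without hydrating the enol ether or opening the β-alkoxy ketone of ring C, and no stereocentre is affected.

**Compound list**

1 | marrubiin (9α-hydroxy-15,16-epoxylabda-13(16),14-dien-19,6β-olide) | C[C@@H]1C[C@@H](O3)[C@H]2[C@@](C)(C3=O)CCC[C@]2(C)[C@@]1(O)CCc1ccoc1 | starting material
2 | marrubenol (15,16-epoxylabda-13(16),14-diene-6β,9α,19-triol) | C[C@@H]1C[C@@H](O)[C@H]2[C@@](C)(CO)CCC[C@]2(C)[C@@]1(O)CCc1ccoc1 | intermediate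
3 | 6β,19-O-(di-tert-butylsilylene)marrubenol | C[C@@H]1C[C@@H](O3)[C@H]2[C@@](C)(CO[Si]3(C(C)(C)C)C(C)(C)C)CCC[C@]2(C)[C@@]1(O)CCc1ccoc1 | intermediate
4 | 6β,19-O-(di-tert-butylsilylene)-9α-hydroxy-14,15,16-trinorlabdan-13-oic acid | C[C@@H]1C[C@@H](O3)[C@H]2[C@@](C)(CO[Si]3(C(C)(C)C)C(C)(C)C)CCC[C@]2(C)[C@@]1(O)CCC(=O)O | intermediate
5 | 6β,19-O-(di-tert-butylsilylene)-14,15,16-trinorlabdan-13,9α-olide | C[C@@H]1C[C@@H](O3)[C@H]2[C@@](C)(CO[Si]3(C(C)(C)C)C(C)(C)C)CCC[C@]2(C)[C@@]12CCC(=O)O2 | intermediate
6 | 12-hydroxy derivative of lactone 5 (C12 epimers) | C[C@@H]1C[C@@H](O3)[C@H]2[C@@](C)(CO[Si]3(C(C)(C)C)C(C)(C)C)CCC[C@]2(C)[C@@]12CC(O)C(=O)O2 | intermediate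
7 | 12-(trimethylsilyloxy) derivative of lactone 5 | C[C@@H]1C[C@@H](O3)[C@H]2[C@@](C)(CO[Si]3(C(C)(C)C)C(C)(C)C)CCC[C@]2(C)[C@@]12CC(O[Si](C)(C)C)C(=O)O2 | intermediate
8 | 6β,19-O-(di-tert-butylsilylene)-9α,13-epoxy-12-(trimethylsilyloxy)-14,15-dinorlabd-13(16)-ene | C[C@@H]1C[C@@H](O3)[C@H]2[C@@](C)(CO[Si]3(C(C)(C)C)C(C)(C)C)CCC[C@]2(C)[C@@]12CC(O[Si](C)(C)C)C(=C)O2 | intermediate
9 | 6β,19-O-(di-tert-butylsilylene)-9α,13-epoxy-14,15-dinorlabd-13(16)-en-12-ol | C[C@@H]1C[C@@H](O3)[C@H]2[C@@](C)(CO[Si]3(C(C)(C)C)C(C)(C)C)CCC[C@]2(C)[C@@]12CC(O)C(=C)O2 | intermediate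
10 | 6β,19-O-(di-tert-butylsilylene)-9α,13-epoxy-14,15-dinorlabd-13(16)-en-12-one | C[C@@H]1C[C@@H](O3)[C@H]2[C@@](C)(CO[Si]3(C(C)(C)C)C(C)(C)C)CCC[C@]2(C)[C@@]12CC(=O)C(=C)O2 | intermediate
11 | 4-vinyl-1,3-dioxolan-2-one (vinylethylene carbonate) | C=CC1COC(=O)O1 | starting material
12 | (13R)-6β,19-O-(di-tert-butylsilylene)-9α,13:15,16-diepoxy-14-vinyllabdan-12-one | C[C@@H]1C[C@@H](O3)[C@H]2[C@@](C)(CO[Si]3(C(C)(C)C)C(C)(C)C)CCC[C@]2(C)[C@@]12CC(=O)[C@]1(C(C=C)COC1)O2 | intermediate
13 | (13R)-6β,19-O-(di-tert-butylsilylene)-9α,13:15,16-diepoxy-12-oxolabdane-14-carbaldehyde | C[C@@H]1C[C@@H](O3)[C@H]2[C@@](C)(CO[Si]3(C(C)(C)C)C(C)(C)C)CCC[C@]2(C)[C@@]12CC(=O)[C@]1(C(C=O)COC1)O2 | intermediate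
14 | (13R)-6β,19-O-(di-tert-butylsilylene)-9α,13:15,16-diepoxylabd-14-en-12-one | C[C@@H]1C[C@@H](O3)[C@H]2[C@@](C)(CO[Si]3(C(C)(C)C)C(C)(C)C)CCC[C@]2(C)[C@@]12CC(=O)[C@]1(C=COC1)O2 | intermediate
15 | (13R)-9α,13:15,16-diepoxy-6β,19-dihydroxylabd-14-en-12-one | C[C@@H]1C[C@@H](O)[C@H]2[C@@](C)(CO)CCC[C@]2(C)[C@@]12CC(=O)[C@]1(C=COC1)O2 | target

**Step count and risks**

Total step count: 11. Longest linear sequence: 11 steps (1 to 15).

Steps most likely to fail:

Step 8. The ligand may discriminate the two nearly equivalent faces of C13 poorly, or the alkoxide may add too slowly to a singly activated enone or attack the C12 carbonyl instead. The fallback sets out from 10: a base-mediated domino oxa-Michael/aldol annulation with glycolaldehyde dimer (1,4-dioxane-2,5-diol, DABCO, CH2Cl2) should again form O–C16 and C13–C14 in one flask and give the 14-hydroxy spiro oxolane F1. Its C13 epimers are separated, and the unwanted one is returned to the basic conditions, where retro-aldol/aldol exchange re-equilibrates it. Dehydration of F1 with Burgess reagent (THF, 50 °C), possible only toward C15, comes back to the route at 14 and bypasses steps 9 and 10.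

Step 10. Decarbonylation may occur without β-hydride elimination and give the saturated oxolane, or the β-alkoxy aldehyde may open by elimination. The fallback sets out from 13: Pinnick oxidation (NaClO2, NaH2PO4, 2-methyl-2-butene, tBuOH/H2O) gives the C14 carboxylic acid F2. Oxidative decarboxylation (Pb(OAc)4, Cu(OAc)2 cat., pyridine, benzene, 80 °C; Kochi reaction) then generates the C14 radical, which is oxidised to the C14=C15 enol ether, and comes back at 14.

Step 2. The silylene may fail to close onto the hindered axial 6β-hydroxyl, leaving a mono-silylated material. The fallback sets out from 2: silylation of the primary hydroxyl with tBu2SiHCl and imidazole (DMF) gives the 19-O-(di-tert-butylhydrosilyl) ether F3. Base-catalysed intramolecular dehydrogenative Si–O coupling (KOtBu cat., THF), driven by loss of hydrogen, closes the ring and comes back at 3.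

**Further compounds**

F1 | step 8 | 6β,19-O-(di-tert-butylsilylene)-9α,13:15,16-diepoxy-14-hydroxylabdan-12-one, C13 configured as in the target (C14 epimers) | C[C@@H]1C[C@@H](O3)[C@H]2[C@@](C)(CO[Si]3(C(C)(C)C)C(C)(C)C)CCC[C@]2(C)[C@@]12CC(=O)[C@]1(C(O)COC1)O2
F2 | step 10 | (13R)-6β,19-O-(di-tert-butylsilylene)-9α,13:15,16-diepoxy-12-oxolabdane-14-carboxylic acid (C14 epimers) | C[C@@H]1C[C@@H](O3)[C@H]2[C@@](C)(CO[Si]3(C(C)(C)C)C(C)(C)C)CCC[C@]2(C)[C@@]12CC(=O)[C@]1(C(C(=O)O)COC1)O2
F3 | step 2 | 19-O-(di-tert-butylhydrosilyl)marrubenol | C[C@@H]1C[C@@H](O)[C@H]2[C@@](C)(CO[SiH](C(C)(C)C)C(C)(C)C)CCC[C@]2(C)[C@@]1(O)CCc1ccoc1
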